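**Retrosynthetic overview**

1. Numbering (cembrane): C1 carries the isopropyl group, C4 the CO2Me group, C7 is the ketone, C8 the methyl-bearing carbinol carbon, and C12 carries the lactone carbonyl C20.
2. Ketoemblide ⇒ C3=C4 by intramolecular Still–Gennari olefination and C4–C5 by Michael addition to a C7 vinyl ketone; the 14-membered carbocycle is closed last, on the preformed ε-lactone 17.
3. Lactone 17 ⇒ C10–C11 by hydroboration / B-alkyl Suzuki–Miyaura ring closure of the acyclic ester 15; the seven-membered ring is formed first.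
4. Enabling feature: C11 is the β-carbon of the α,β-unsaturated ε-lactone and C10 is the end of a two-carbon arm on the quaternary carbinol C8. A C8 vinyl group and a C11 enol triflate, tied together by the C20(=O)–O–C8 ester, are therefore an sp3-boron / sp2-triflate pair, and the ring fixes the C11=C12 geometry.
5. 15 ⇒ tertiary vinyl carbinol 11 (C8 from (R)-2-methylglycidol) + acid 8 (C1=C2 geometry from hydroalumination–iodination of an alkynol and a first B-alkyl coupling).

Key step: step 10

Assumption: the SMILES is read as (8S), with CO2Me cis to C2 at C3=C4 and the isopropyl group trans to C3 at C1=C2; (R)-2-methylglycidol is taken as a commercial single enantiomer (it is the Sharpless epoxidation product of 2-methylprop-2-en-1-ol).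

**Route**

Step 1
Reactants: 1 4-methylpent-2-yn-1-ol
Product: 3 (2Z)-3-iodo-4-methylpent-2-en-1-ol, via cyclic alkenylalanate 2 (not isolated)
Conditions: NaAlH2(OCH2CH2OMe)2, THF, 0 °C to rt; then I2, THF, −78 to 0 °C
Reagents that add atoms: iodine, II
Why: Alkoxide-directed trans-hydroalumination of the propargylic alcohol places aluminium on C3 in a five-membered chelate, and iodinolysis with retention should give the (Z)-iodoalkene that fixes the later C1=C2 geometry (hydroalumination–iodination of an alk-2-yn-1-ol).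

Step 2
Reactants: 3 (2Z)-3-iodo-4-methylpent-2-en-1-ol
Product: 4 tert-butyl{[(2Z)-3-iodo-4-methylpent-2-en-1-yl]oxy}dimethylsilane
Conditions: TBSCl, imidazole, CH2Cl2, 0 °C to rt
Reagents that add atoms: tert-butyldimethylsilyl chloride, CC(C)(C)[Si](C)(C)Cl
Why: Imidazole-promoted silylation of a primary allylic alcohol is routine and protects this oxygen through the base-mediated steps that follow.

Step 3
Reactants: 4 tert-butyl{[(2Z)-3-iodo-4-methylpent-2-en-1-yl]oxy}dimethylsilane; 5 methyl but-3-enoate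
Product: 7 methyl (5E)-7-[(tert-butyldimethylsilyl)oxy]-5-(propan-2-yl)hept-5-enoate, via B-alkyl-9-BBN adduct 6 (not isolated)
Conditions: 5, 9-BBN, THF, 0 °C to rt; then 4, Pd(dppf)Cl2 (cat.), AsPh3 (cat.), Cs2CO3, DMF/H2O, rt
Reagents that add atoms: none
Why: 9-BBN adds to the terminal alkene of 5 with boron on the terminal carbon, and sp3–sp2 Suzuki–Miyaura coupling with the vinyl iodide proceeds with retention, so the new chain ends up cis to the CH2OSi group.

Step 4
Reactants: 7 methyl (5E)-7-[(tert-butyldimethylsilyl)oxy]-5-(propan-2-yl)hept-5-enoate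
Product: 8 (5E)-7-[(tert-butyldimethylsilyl)oxy]-5-(propan-2-yl)hept-5-enoic acid
Conditions: LiOH, THF/MeOH/H2O, rt; then 1 M HCl to pH 4, 0 °C
Reagents that add atoms: lithium hydroxide, [Li+].[OH-]
Why: Saponification of the methyl ester with LiOH leaves the primary allylic silyl ether and the trisubstituted alkene untouched.

Step 5
Reactants: 9 (R)-2-methylglycidol
Product: 10 (2S)-2-{[(4-methoxyphenyl)methoxy]methyl}-2-methyloxirane
Conditions: NaH, 4-methoxybenzyl chloride, n-Bu4NI (cat.), THF/DMF, 0 °C to rt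
Reagents that add atoms: 4-methoxybenzyl chloride, COc1ccc(CCl)cc1
Why: Williamson etherification of the primary alkoxide does not touch the quaternary stereocenter, and the only possible Payne rearrangement of this epoxy alcohol is degenerate and stereoretentive (the descriptor changes from R to S only through the priority rules).

Step 6
Reactants: 10 (2S)-2-{[(4-methoxyphenyl)methoxy]methyl}-2-methyloxirane
Product: 11 (2S)-1-[(4-methoxyphenyl)methoxy]-2-methylbut-3-en-2-ol
Conditions: Me3SI, n-BuLi, THF, −10 °C to rt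
Reagents that add atoms: trimethylsulfonium iodide, C[S+](C)C.[I-]
Why: Dimethylsulfonium methylide opens the epoxide at its unsubstituted carbon and the resulting betaine loses dimethyl sulfide, a known one-carbon homologation of epoxides to allylic alcohols that leaves the quaternary center (the future C8) unchanged.

Step 7
Reactants: 8 (5E)-7-[(tert-butyldimethylsilyl)oxy]-5-(propan-2-yl)hept-5-enoic acid; 11 (2S)-1-[(4-methoxyphenyl)methoxy]-2-methylbut-3-en-2-ol
Product: 13 (2S)-1-[(4-methoxyphenyl)methoxy]-2-methylbut-3-en-2-yl (5E)-7-[(tert-butyldimethylsilyl)oxy]-5-(propan-2-yl)hept-5-enoate, via acid chloride 12 (not isolated)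
Conditions: 8, 1-chloro-N,N,2-trimethylprop-1-en-1-amine, CH2Cl2, 0 °C to rt; 11, n-BuLi, THF, −78 °C; then 12, −78 to 0 °C
Reagents that add atoms: none
Why: Acylation of a preformed lithium tert-alkoxide with an acid chloride made under neutral conditions is the standard esterification of hindered tertiary allylic alcohols and tolerates the silyl and PMB ethers.

Step 8
Reactants: 13 (2S)-1-[(4-methoxyphenyl)methoxy]-2-methylbut-3-en-2-yl (5E)-7-[(tert-butyldimethylsilyl)oxy]-5-(propan-2-yl)hept-5-enoate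
Product: 14 the 2-formyl derivative of 13 (C2 epimers in equilibrium with the enol)
Conditions: LiN(i-Pr)2, THF, −78 °C; HCO2CH2CF3, −78 °C; AcOH quench
Reagents that add atoms: 2,2,2-trifluoroethyl formate, O=COCC(F)(F)F
Why: Crossed Claisen formylation of the ester lithium enolate with the activated formate is fast at −78 °C, where the enolate of this allylic ester should not undergo Ireland–Claisen rearrangement.

Step 9
Reactants: 14 the 2-formyl derivative of 13
Product: 15 (2S)-1-[(4-methoxyphenyl)methoxy]-2-methylbut-3-en-2-yl (2Z,5E)-7-[(tert-butyldimethylsilyl)oxy]-5-(propan-2-yl)-2-({[(trifluoromethyl)sulfonyl]oxy}methylidene)hept-5-enoate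
Conditions: NaH, THF, 0 °C; then PhNTf2, 0 °C to rt
Reagents that add atoms: N-phenylbis(trifluoromethanesulfonimide), O=S(=O)(N(c1ccccc1)S(=O)(=O)C(F)(F)F)C(F)(F)F
Why: The sodium enolate of the formyl ester is a U-shaped chelate, so O-triflation should give the enol triflate with the triflate cis to the ester carbonyl (chelation-controlled enol triflate formation of a 1,3-dicarbonyl compound).

Step 10
Reactants: 15 the (2Z)-enol triflate ester
Product: 17 (7S)-3-{(3E)-5-[(tert-butyldimethylsilyl)oxy]-3-(propan-2-yl)pent-3-en-1-yl}-7-{[(4-methoxyphenyl)methoxy]methyl}-7-methyl-6,7-dihydrooxepin-2(5H)-one, via B-alkyl-9-BBN adduct 16 (not isolated)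
Conditions: 9-BBN, THF, 0 °C to rt; then slow addition to Pd(dppf)Cl2 (10 mol %), AsPh3, K3PO4·H2O, THF/DMF, 60 °C, 2 mM
Reagents that add atoms: none
Why: 9-BBN adds only to the monosubstituted C9=C10 alkene (boron on C10); zerovalent palladium then inserts into the C11–OTf bond with retention, base-assisted transmetalation delivers the C10 alkyl group within the same molecule, and reductive elimination forms C10–C11. The closest known reaction type is the intramolecular hydroboration / B-alkyl Suzuki–Miyaura ring closure, together with intermolecular couplings of alkyl-9-BBN reagents with β-triflyloxy enoates. The oxepinone closes by sp3–sp2 reductive elimination from an eight-membered palladacycle in which the C20 ester adopts its s-cis rotamer, so the new bond is endocyclic to the ester tether. No stereocenter is created: C8 is not involved, and the C11=C12 geometry follows from the cis arrangement of triflate and ester in 15, transferred with retention and then locked by the ring. The step needs chemoselective hydroboration, secured by the preference of 9-BBN for the terminal alkene and by full consumption of the allylic ester before palladium is added (which excludes π-allyl ionisation). It also needs ring closure to win over oligomerisation and β-hydride elimination, secured by high dilution, the dppf ligand and the gem-disubstituted C8.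

Step 11
Reactants: 17 the PMB-protected lactone
Product: 18 (7S)-3-{(3E)-5-[(tert-butyldimethylsilyl)oxy]-3-(propan-2-yl)pent-3-en-1-yl}-7-(hydroxymethyl)-7-methyl-6,7-dihydrooxepin-2(5H)-one
Conditions: DDQ, CH2Cl2/pH 7 buffer, 0 °C
Reagents that add atoms: none
Why: DDQ oxidizes the electron-rich PMB ether to a hemiacetal that collapses to the alcohol, a standard oxidative debenzylation that spares the silyl ether, the alkenes and the lactone.

Step 12
Reactants: 18 the hydroxymethyl lactone
Product: 19 (2S)-6-{(3E)-5-[(tert-butyldimethylsilyl)oxy]-3-(propan-2-yl)pent-3-en-1-yl}-2-methyl-7-oxo-2,3,4,7-tetrahydrooxepine-2-carbaldehyde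
Conditions: Dess–Martin periodinane, NaHCO3, CH2Cl2, 0 °C to rt
Reagents that add atoms: none
Why: Buffered Dess–Martin oxidation converts the primary alcohol into a non-enolisable α-acyloxy aldehyde without base, which avoids acyl migration from the tertiary oxygen.

Step 13
Reactants: 19 the lactone aldehyde
Product: 20 (7S)-3-{(3E)-5-[(tert-butyldimethylsilyl)oxy]-3-(propan-2-yl)pent-3-en-1-yl}-7-(1-hydroxyprop-2-en-1-yl)-7-methyl-6,7-dihydrooxepin-2(5H)-one (both carbinol epimers)
Conditions: CH2=CHMgBr, THF, −78 °C; AcOH quench at −78 °C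
Reagents that add atoms: vinylmagnesium bromide, C=C[Mg]Br
Why: At −78 °C the Grignard reagent adds to the aldehyde much faster than to the hindered conjugated lactone, and the new carbinol center needs no control because step 14 removes it.

Step 14
Reactants: 20 the allylic alcohol
Product: 21 (7S)-3-{(3E)-5-[(tert-butyldimethylsilyl)oxy]-3-(propan-2-yl)pent-3-en-1-yl}-7-methyl-7-(prop-2-enoyl)-6,7-dihydrooxepin-2(5H)-one
Conditions: Dess–Martin periodinane, NaHCO3, CH2Cl2, 0 °C
Reagents that add atoms: none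
Why: Dess–Martin oxidation of the secondary allylic alcohol gives the vinyl ketone and erases the temporary stereocenter at C7.

Step 15
Reactants: 21 the vinyl ketone; 22 methyl 2-[bis(2,2,2-trifluoroethoxy)phosphoryl]acetate
Product: 23 methyl 2-[bis(2,2,2-trifluoroethoxy)phosphoryl]-5-[(2S)-6-{(3E)-5-[(tert-butyldimethylsilyl)oxy]-3-(propan-2-yl)pent-3-en-1-yl}-2-methyl-7-oxo-2,3,4,7-tetrahydrooxepin-2-yl]-5-oxopentanoate (epimers at C2 of the pentanoate)
Conditions: 22 (excess), Cs2CO3 (cat.), THF, 0 °C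
Reagents that add atoms: none
Why: Base-catalysed Michael addition of the soft phosphonoacetate anion to the unhindered vinyl ketone forms C4–C5, and the new center at C4 is irrelevant because it becomes sp2 in step 18.

Step 16
Reactants: 23 the silyl-protected keto phosphonate
Product: 24 the corresponding primary allylic alcohol
Conditions: HF·pyridine, pyridine, THF, 0 °C to rt
Reagents that add atoms: none
Why: Buffered HF·pyridine cleaves the primary silyl ether without affecting the lactone, ketone or phosphonate (fluoride desilylation).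

Step 17
Reactants: 24 the allylic alcohol
Product: 25 the corresponding (E)-enal, with a (3E)-5-oxo-3-(propan-2-yl)pent-3-en-1-yl side chain on the lactone
Conditions: MnO2, CH2Cl2, rt
Reagents that add atoms: none
Why: MnO2 oxidizes the allylic alcohol to the enal under neutral conditions, so the C1=C2 geometry and the acidic phosphonate are not disturbed.

Step 18
Reactants: 25 the keto phosphonate enal
Product: 26 ketoemblide
Conditions: K2CO3, 18-crown-6, toluene, −20 to 0 °C, slow addition, 1 mM
Reagents that add atoms: none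
Why: Intramolecular Still–Gennari variant of the Horner–Wadsworth–Emmons reaction: the bis(trifluoroethyl) phosphonate eliminates rapidly from the kinetic adduct and should give the C3=C4 alkene with CO2Me cis to C2, while high dilution favours closure of the 14-membered ring over oligomers.

**Compound list**

1 | 4-methylpent-2-yn-1-ol | CC(C)C#CCO | starting material
2 | sodium 2,2-bis(2-methoxyethoxy)-3-(propan-2-yl)-2,5-dihydro-1,2-oxaalumol-2-uide (cyclic alkenylalanate) | CC(C)C1=CCO[Al-]1(OCCOC)OCCOC.[Na+] | intermediate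
3 | (2Z)-3-iodo-4-methylpent-2-en-1-ol | OC/C=C(\I)C(C)C | intermediate
4 | tert-butyl{[(2Z)-3-iodo-4-methylpent-2-en-1-yl]oxy}dimethylsilane | CC(C)(C)[Si](C)(C)OC/C=C(\I)C(C)C | intermediate
5 | methyl but-3-enoate | C=CCC(=O)OC | starting material
6 | methyl 4-(9-borabicyclo[3.3.1]nonan-9-yl)butanoate | COC(=O)CCCB1C2CCCC1CCC2 | intermediate
7 | methyl (5E)-7-[(tert-butyldimethylsilyl)oxy]-5-(propan-2-yl)hept-5-enoate | COC(=O)CCC/C(C(C)C)=C\CO[Si](C)(C)C(C)(C)C | intermediate
8 | (5E)-7-[(tert-butyldimethylsilyl)oxy]-5-(propan-2-yl)hept-5-enoic acid | OC(=O)CCC/C(C(C)C)=C\CO[Si](C)(C)C(C)(C)C | intermediate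
9 | (R)-2-methylglycidol, [(2R)-2-methyloxiran-2-yl]methanol | C1[C@](C)(O1)CO | starting material
10 | (2S)-2-{[(4-methoxyphenyl)methoxy]methyl}-2-methyloxirane | C1[C@](C)(O1)COCc2ccc(OC)cc2 | intermediate
11 | (2S)-1-[(4-methoxyphenyl)methoxy]-2-methylbut-3-en-2-ol | C=C[C@](C)(O)COCc1ccc(OC)cc1 | intermediate
12 | (5E)-7-[(tert-butyldimethylsilyl)oxy]-5-(propan-2-yl)hept-5-enoyl chloride | ClC(=O)CCC/C(C(C)C)=C\CO[Si](C)(C)C(C)(C)C | intermediate
13 | (2S)-1-[(4-methoxyphenyl)methoxy]-2-methylbut-3-en-2-yl (5E)-7-[(tert-butyldimethylsilyl)oxy]-5-(propan-2-yl)hept-5-enoate | C=C[C@](C)(OC(=O)CCC/C(C(C)C)=C\CO[Si](C)(C)C(C)(C)C)COCc1ccc(OC)cc1 | intermediate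
14 | (2S)-1-[(4-methoxyphenyl)methoxy]-2-methylbut-3-en-2-yl (5E)-7-[(tert-butyldimethylsilyl)oxy]-2-formyl-5-(propan-2-yl)hept-5-enoate (C2 epimers, enol tautomer present) | C=C[C@](C)(OC(=O)C(C=O)CC/C(C(C)C)=C\CO[Si](C)(C)C(C)(C)C)COCc1ccc(OC)cc1 | intermediate
15 | (2S)-1-[(4-methoxyphenyl)methoxy]-2-methylbut-3-en-2-yl (2Z,5E)-7-[(tert-butyldimethylsilyl)oxy]-5-(propan-2-yl)-2-({[(trifluoromethyl)sulfonyl]oxy}methylidene)hept-5-enoate | C=C[C@](C)(OC(=O)/C(=C\OS(=O)(=O)C(F)(F)F)CC/C(C(C)C)=C\CO[Si](C)(C)C(C)(C)C)COCc1ccc(OC)cc1 | intermediate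
16 | (2S)-4-(9-borabicyclo[3.3.1]nonan-9-yl)-1-[(4-methoxyphenyl)methoxy]-2-methylbutan-2-yl ester corresponding to 15 | B1(C2CCCC1CCC2)CC[C@](C)(OC(=O)/C(=C\OS(=O)(=O)C(F)(F)F)CC/C(C(C)C)=C\CO[Si](C)(C)C(C)(C)C)COCc1ccc(OC)cc1 | intermediate
17 | (7S)-3-{(3E)-5-[(tert-butyldimethylsilyl)oxy]-3-(propan-2-yl)pent-3-en-1-yl}-7-{[(4-methoxyphenyl)methoxy]methyl}-7-methyl-6,7-dihydrooxepin-2(5H)-one | CC(C)(C)[Si](C)(C)OC\C=C(\C(C)C)CCC1=CCC[C@](C)(OC1=O)COCc2ccc(OC)cc2 | intermediate
18 | (7S)-3-{(3E)-5-[(tert-butyldimethylsilyl)oxy]-3-(propan-2-yl)pent-3-en-1-yl}-7-(hydroxymethyl)-7-methyl-6,7-dihydrooxepin-2(5H)-one | CC(C)(C)[Si](C)(C)OC\C=C(\C(C)C)CCC1=CCC[C@](C)(OC1=O)CO | intermediate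
19 | (2S)-6-{(3E)-5-[(tert-butyldimethylsilyl)oxy]-3-(propan-2-yl)pent-3-en-1-yl}-2-methyl-7-oxo-2,3,4,7-tetrahydrooxepine-2-carbaldehyde | CC(C)(C)[Si](C)(C)OC\C=C(\C(C)C)CCC1=CCC[C@](C)(OC1=O)C=O | intermediate
20 | (7S)-3-{(3E)-5-[(tert-butyldimethylsilyl)oxy]-3-(propan-2-yl)pent-3-en-1-yl}-7-(1-hydroxyprop-2-en-1-yl)-7-methyl-6,7-dihydrooxepin-2(5H)-one (carbinol epimers) | CC(C)(C)[Si](C)(C)OC\C=C(\C(C)C)CCC1=CCC[C@](C)(OC1=O)C(O)C=C | intermediate
21 | (7S)-3-{(3E)-5-[(tert-butyldimethylsilyl)oxy]-3-(propan-2-yl)pent-3-en-1-yl}-7-methyl-7-(prop-2-enoyl)-6,7-dihydrooxepin-2(5H)-one | CC(C)(C)[Si](C)(C)OC\C=C(\C(C)C)CCC1=CCC[C@](C)(OC1=O)C(=O)C=C | intermediate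
22 | methyl 2-[bis(2,2,2-trifluoroethoxy)phosphoryl]acetate | COC(=O)CP(=O)(OCC(F)(F)F)OCC(F)(F)F | starting material
23 | methyl 2-[bis(2,2,2-trifluoroethoxy)phosphoryl]-5-[(2S)-6-{(3E)-5-[(tert-butyldimethylsilyl)oxy]-3-(propan-2-yl)pent-3-en-1-yl}-2-methyl-7-oxo-2,3,4,7-tetrahydrooxepin-2-yl]-5-oxopentanoate (C2 epimers) | CC(C)(C)[Si](C)(C)OC\C=C(\C(C)C)CCC1=CCC[C@](C)(OC1=O)C(=O)CCC(C(=O)OC)P(=O)(OCC(F)(F)F)OCC(F)(F)F | intermediate
24 | methyl 2-[bis(2,2,2-trifluoroethoxy)phosphoryl]-5-[(2S)-6-{(3E)-5-hydroxy-3-(propan-2-yl)pent-3-en-1-yl}-2-methyl-7-oxo-2,3,4,7-tetrahydrooxepin-2-yl]-5-oxopentanoate | OC\C=C(\C(C)C)CCC1=CCC[C@](C)(OC1=O)C(=O)CCC(C(=O)OC)P(=O)(OCC(F)(F)F)OCC(F)(F)F | intermediate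
25 | methyl 2-[bis(2,2,2-trifluoroethoxy)phosphoryl]-5-[(2S)-2-methyl-7-oxo-6-{(3E)-5-oxo-3-(propan-2-yl)pent-3-en-1-yl}-2,3,4,7-tetrahydrooxepin-2-yl]-5-oxopentanoate | O=C\C=C(\C(C)C)CCC1=CCC[C@](C)(OC1=O)C(=O)CCC(C(=O)OC)P(=O)(OCC(F)(F)F)OCC(F)(F)F | intermediate
26 | ketoemblide, (8S); methyl ester on C4, C7 ketone, C20–O–C8 ε-lactone | COC(=O)/C1=C\C=C(\C(C)C)CCC2=CCC[C@](C)(OC2=O)C(=O)CC1 | target

**Step count and risks**

Total step count: 18. Longest linear sequence: 16 steps (steps 1–4, then 7–18).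

Steps most likely to fail:

1. Step 10. The ring closure may lose to intermolecular coupling, protodeboronation or slow transmetalation, because the ester must reach its s-cis rotamer in the palladacycle. Fallback (sets out from 7 and 11, returns at 17): form C10–C11 between two molecules and close the ring through the C–O bond. Ester 7 is formylated and triflated as in steps 8 and 9 to give the methyl 2-formyl ester F1 and then the methyl (Z)-enol triflate F2. Carbinol 11 is treated with two equivalents of 9-BBN, the first capping the hydroxyl group, to give the bis-boryl adduct F3. Coupling of F3 with F2 under the conditions of step 10 should give the hydroxy (Z)-enoate F4. Its tertiary alkoxide (NaH cat., toluene, 4 Å sieves, 60 °C) should then close onto the cis-disposed methyl ester to give 17.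

2. Step 18. The ring-closing olefination may show poor control of the C3=C4 geometry or give oligomers. Fallback (sets out from 20, returns at 26): set the geometry between two molecules and close the ring by a second hydroboration / B-alkyl coupling at C4–C5. HF·pyridine gives the diol F5, and TEMPO/PhI(OAc)2 oxidizes only the primary allylic alcohol to the hydroxy enal F6. Olefination with methyl 2-bromo-2-[bis(2,2,2-trifluoroethoxy)phosphoryl]acetate (KN(SiMe3)2, 18-crown-6, THF, −78 °C), a reagent of the Still–Gennari type that places bromine trans to the aldehyde-derived carbon, gives the (2E)-bromodienoate F7. Excess 9-BBN gives the boryl adduct F8, and intramolecular B-alkyl Suzuki–Miyaura coupling under the conditions of step 3 at high dilution should close C4–C5 with retention to give the macrocyclic alcohol F9. Dess–Martin oxidation then gives 26.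

3. Step 9. Geometric control in the enol triflate formation may be poor, and only the isomer with triflate cis to the ester can close in step 10. Fallback (sets out from 15 in any isomer ratio, returns at 17): a radical closure that does not depend on the alkene geometry. 9-BBN followed by Me3NO gives the primary alcohol F10, and I2, PPh3 and imidazole give the iodide F11. Bu3SnH (slow addition) with AIBN in benzene at 80 °C should give the saturated β-triflyloxy lactone F12 by 7-endo radical addition to the oxygen-bearing β-carbon of the acrylate, the mode of attack known for β-alkoxyacrylates. DBU then eliminates triflate to give 17; both isomers converge because the alkene is re-formed inside the ring.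

Further compounds
F1 | step 10 | methyl (5E)-7-[(tert-butyldimethylsilyl)oxy]-2-formyl-5-(propan-2-yl)hept-5-enoate | COC(=O)C(C=O)CC/C(C(C)C)=C\CO[Si](C)(C)C(C)(C)C
F2 | step 10 | methyl (2Z,5E)-7-[(tert-butyldimethylsilyl)oxy]-5-(propan-2-yl)-2-({[(trifluoromethyl)sulfonyl]oxy}methylidene)hept-5-enoate | COC(=O)/C(=C\OS(=O)(=O)C(F)(F)F)CC/C(C(C)C)=C\CO[Si](C)(C)C(C)(C)C
F3 | step 10 | 9-{(3S)-3-[(9-borabicyclo[3.3.1]nonan-9-yl)oxy]-4-[(4-methoxyphenyl)methoxy]-3-methylbutyl}-9-borabicyclo[3.3.1]nonane | B1(C2CCCC1CCC2)CC[C@](C)(OB3C4CCCC3CCC4)COCc5ccc(OC)cc5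
F4 | step 10 | methyl (2Z,5E)-7-[(tert-butyldimethylsilyl)oxy]-2-{(4S)-4-hydroxy-5-[(4-methoxyphenyl)methoxy]-4-methylpentylidene}-5-(propan-2-yl)hept-5-enoate | COC(=O)/C(=C\CC[C@](C)(O)COCc1ccc(OC)cc1)CC/C(C(C)C)=C\CO[Si](C)(C)C(C)(C)C
F5 | step 18 | (7S)-7-(1-hydroxyprop-2-en-1-yl)-3-[(3E)-5-hydroxy-3-(propan-2-yl)pent-3-en-1-yl]-7-methyl-6,7-dihydrooxepin-2(5H)-one | OC\C=C(\C(C)C)CCC1=CCC[C@](C)(OC1=O)C(O)C=C
F6 | step 18 | (2E)-5-[(7S)-7-(1-hydroxyprop-2-en-1-yl)-7-methyl-2-oxo-2,5,6,7-tetrahydrooxepin-3-yl]-3-(propan-2-yl)pent-2-enal | O=C\C=C(\C(C)C)CCC1=CCC[C@](C)(OC1=O)C(O)C=C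
F7 | step 18 | methyl (2E,4E)-2-bromo-7-[(7S)-7-(1-hydroxyprop-2-en-1-yl)-7-methyl-2-oxo-2,5,6,7-tetrahydrooxepin-3-yl]-5-(propan-2-yl)hepta-2,4-dienoate | COC(=O)/C(Br)=C\C=C(\C(C)C)CCC1=CCC[C@](C)(OC1=O)C(O)C=C
F8 | step 18 | 9-BBN adduct of F7, boron on the terminal carbon of the former vinyl group and on the carbinol oxygen | COC(=O)/C(Br)=C\C=C(\C(C)C)CCC1=CCC[C@](C)(OC1=O)C(OB2C3CCCC2CCC3)CCB4C5CCCC4CCC5
F9 | step 18 | 7-deoxo-7-hydroxyketoemblide (C7 epimers) | COC(=O)/C1=C\C=C(\C(C)C)CCC2=CCC[C@](C)(OC2=O)C(O)CC1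
F10 | step 9 | (2S)-4-hydroxy-1-[(4-methoxyphenyl)methoxy]-2-methylbutan-2-yl (5E)-7-[(tert-butyldimethylsilyl)oxy]-5-(propan-2-yl)-2-({[(trifluoromethyl)sulfonyl]oxy}methylidene)hept-5-enoate (either geometry at C2) | OCC[C@](C)(OC(=O)C(=COS(=O)(=O)C(F)(F)F)CC/C(C(C)C)=C\CO[Si](C)(C)C(C)(C)C)COCc1ccc(OC)cc1
F11 | step 9 | (2S)-4-iodo-1-[(4-methoxyphenyl)methoxy]-2-methylbutan-2-yl (5E)-7-[(tert-butyldimethylsilyl)oxy]-5-(propan-2-yl)-2-({[(trifluoromethyl)sulfonyl]oxy}methylidene)hept-5-enoate (either geometry at C2) | ICC[C@](C)(OC(=O)C(=COS(=O)(=O)C(F)(F)F)CC/C(C(C)C)=C\CO[Si](C)(C)C(C)(C)C)COCc1ccc(OC)cc1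
F12 | step 9 | (7S)-3-{(3E)-5-[(tert-butyldimethylsilyl)oxy]-3-(propan-2-yl)pent-3-en-1-yl}-7-{[(4-methoxyphenyl)methoxy]methyl}-7-methyl-2-oxooxepan-4-yl trifluoromethanesulfonate (diastereomers at C3 and C4) | CC(C)(C)[Si](C)(C)OC\C=C(\C(C)C)CCC1C(OS(=O)(=O)C(F)(F)F)CC[C@](C)(OC1=O)COCc2ccc(OC)cc2
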